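**Assumption:** the SMILES is taken at face value as the (S,S,S) isomer (trans-2,3-dihydrobenzofuran; 4-hydroxyphenyl on the seven-membered ring anti to the furan C2 branch). Catalogue reagents such as TRIP, Hantzsch ester and ent-Shi ketone count as commercially available. The route is a paper design and has not been run.

## Retrosynthetic overview

1. Ampelopsin B ⇐ global O-deprotection of a tetracycle whose dihydrobenzofuran C–O bond is made last, by an inverting Mitsunobu etherification.
2. Seven-membered ring ⇐ stereospecific 7-exo Friedel–Crafts opening of an (S,S)-stilbene oxide by the resorcinol ring. This makes the furan C3–aryl bond, not the biomimetic benzylic-cation closure from an ε-viniferin precursor.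
3. Epoxide ⇐ Shi epoxidation of an E-stilbene installed by Heck reaction on an aryl triflate.
4. The first stereocentre (the CH bearing the 4-oxyphenyl group) ⇐ chiral phosphoric acid transfer hydrogenation of an o-hydroxy-triarylethylene via its o-quinone methide; the directing phenol then becomes the triflate.
5. Triarylethylene ⇐ benzyl Grignard + 2-hydroxybenzophenone ⇐ Friedel–Crafts acylation of 1,3,5-trimethoxybenzene.

Ring order: seven-membered carbocycle (step 7), then dihydrobenzofuran (step 9).

## Forward route

**Step 1**
Reactants: 1 (1,3,5-trimethoxybenzene), 2 (4-methoxybenzoyl chloride)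
Product: 3, (2-hydroxy-4,6-dimethoxyphenyl)(4-methoxyphenyl)methanone
Conditions: AlCl3 (2.5 equiv), CH2Cl2, 0 °C → rt
Reagents that add atoms: none (all atoms from 1 and 2)
Why: Friedel–Crafts acylation, then chelation-directed cleavage by excess AlCl3 of only the OMe ortho to the new carbonyl; no stereocentre.

**Step 2**
Reactants: 3; 4 (3,5-bis(benzyloxy)benzyl bromide, used as its Grignard reagent)
Product: 5, 2-[2-(3,5-bis(benzyloxy)phenyl)-1-(4-methoxyphenyl)ethenyl]-3,5-dimethoxyphenol (E/Z mixture)
Conditions: 4, Mg, Et2O, 0 °C (slow addition); 3 (0.33 equiv), THF, 0 → 40 °C; aq NH4Cl; then p-TsOH (5 mol %), PhMe, rt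
Reagents that add atoms: none (all atoms from 3 and 4)
Why: Grignard 1,2-addition (first equivalent deprotonates the phenol), then E1 dehydration of the highly stabilised tertiary benzylic alcohol; alkene geometry is irrelevant because both isomers give the same o-quinone methide in step 3.

**Step 3**
Reactants: 5
Product: 6, 2-[(1S)-2-(3,5-bis(benzyloxy)phenyl)-1-(4-methoxyphenyl)ethyl]-3,5-dimethoxyphenol
Conditions: TRIP (5 mol %, enantiomer as required for (S)-6), Hantzsch ester (1.5 equiv), CH2Cl2, 30 °C; recrystallise to upgrade ee
Reagents that add atoms: none (Hantzsch ester delivers only H)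
Why: Proposed new method: the acid protonates the alkene at the CH(aryl) carbon to give an o-quinone methide stabilised by the 2-OH/4,6-OMe ring and the anisyl group, and the catalyst, bound to both the quinone methide carbonyl and the Hantzsch N–H, delivers hydride to one face of the exocyclic carbon to set the (S) centre. The closest known reaction is the phosphoric-acid-catalysed asymmetric transfer hydrogenation of o-hydroxy-1,1-diarylethenes to 1,1-diarylethanes. The catalyst hand that delivers 6 is settled by the first run.

**Step 4**
Reactants: 6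
Product: 7, 2-[(1S)-2-(3,5-bis(benzyloxy)phenyl)-1-(4-methoxyphenyl)ethyl]-3,5-dimethoxyphenyl trifluoromethanesulfonate
Conditions: Tf2O, pyridine, CH2Cl2, 0 °C
Reagents that add atoms: triflic anhydride, O=S(=O)(OS(=O)(=O)C(F)(F)F)C(F)(F)F
Why: Phenol O-sulfonylation turns the directing OH into a cross-coupling handle; the stereocentre is untouched.

**Step 5**
Reactants: 7; 8 (4-acetoxystyrene)
Product: 9, 4-[(E)-2-{2-[(1S)-2-(3,5-bis(benzyloxy)phenyl)-1-(4-methoxyphenyl)ethyl]-3,5-dimethoxyphenyl}ethenyl]phenyl acetate
Conditions: PdCl2(PPh3)2 (5 mol %), LiCl, Et3N, BHT, DMF, 100 °C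
Reagents that add atoms: none (all atoms from 7 and 8)
Why: Mizoroki–Heck reaction of the aryl triflate (LiCl enforces the neutral pathway) gives β-arylation and the E-stilbene by syn-insertion/syn-β-H elimination; the acetate keeps this aryl group electron-poor for steps 7 and 9.

**Step 6**
Reactants: 9
Product: 10, 4-[(2S,3S)-3-{2-[(1S)-2-(3,5-bis(benzyloxy)phenyl)-1-(4-methoxyphenyl)ethyl]-3,5-dimethoxyphenyl}oxiran-2-yl]phenyl acetate
Conditions: ent-Shi ketone (L-fructose-derived, 30 mol %), Oxone, K2CO3, Bu4NHSO4, MeCN/DMM/aq Na2B4O7–EDTA buffer (pH 10.5), 0 °C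
Reagents that add atoms: Oxone (potassium peroxymonosulfate), OOS(=O)(=O)[O-].[K+]
Why: Shi asymmetric epoxidation of a trans-stilbene through the spiro dioxirane transition state is reagent-controlled; the D-fructose ketone gives (R,R)-stilbene oxides, so the enantiomeric ketone gives the (S,S)-epoxide. Aryl acetates should survive, as enol esters are tolerated under these conditions.

**Step 7**
Reactants: 10
Product: 11, 4-[(R)-hydroxy{(5S,10S)-2,4-bis(benzyloxy)-7,9-dimethoxy-10-(4-methoxyphenyl)-10,11-dihydro-5H-dibenzo[a,d][7]annulen-5-yl}methyl]phenyl acetate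
Conditions: HFIP (0.01 M), 0 °C → rt
Reagents that add atoms: none
Why: Proposed new method: HFIP hydrogen-bond activation lets the only arene carbon that is both doubly activated (ortho/para to two OBn) and within reach attack the epoxide carbon next to the dimethoxyaryl ring anti to the C–O bond (7-exo-tet, SN2-like Friedel–Crafts alkylation). This inverts that carbon to (S) and leaves the other C–O bond intact as the (R)-carbinol; neither epoxide carbon is strongly cation-stabilised (4-AcO-aryl and meta-dimethoxyaryl), which disfavours Meinwald rearrangement. The closest known reactions are the inverting HFIP- or Lewis-acid-promoted Friedel–Crafts alkylations of electron-rich arenes with aryl epoxides (epoxy-arene cyclisation).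

**Step 8**
Reactants: 11
Product: 12, 4-[(R)-hydroxy{(5S,10S)-2,4-dihydroxy-7,9-dimethoxy-10-(4-methoxyphenyl)-10,11-dihydro-5H-dibenzo[a,d][7]annulen-5-yl}methyl]phenyl acetate
Conditions: H2 (1 atm), 10% Pd/C, EtOAc, rt (monitor; stop at full debenzylation)
Reagents that add atoms: none
Why: Hydrogenolysis of the two aryl benzyl ethers; the secondary benzylic alcohol on the electron-poor aryl, the acetate and the methyl ethers are much slower to react; no stereocentre is touched.

**Step 9**
Reactants: 12
Product: 13, ampelopsin B tri-O-methyl ether 4-O-acetate: the tetracycle of the target with OMe on the resorcinol ring of the seven-membered ring (×2) and on the 4-oxyphenyl at the benzylic CH, OAc on the aryl at furan C2, and one free OH on the benzofuran ring; (2S,3S)-trans-dihydrobenzofuran, (S) at the benzylic CH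
Conditions: PPh3, DIAD, THF (0.01 M), 0 °C → rt
Reagents that add atoms: none
Why: Intramolecular Mitsunobu etherification; the ortho phenol displaces the activated (R)-carbinol in a 5-exo-tet SN2 with inversion, giving the (2S) centre and hence the trans-2,3-dihydrobenzofuran; the electron-poor aryl suppresses SN1 scrambling and the para OH cannot reach.

**Step 10**
Reactants: 13
Product: 14, ampelopsin B
Conditions: BBr3 (10 equiv), CH2Cl2, −78 °C → rt; then MeOH, 0 → 40 °C
Reagents that add atoms: none
Why: Global aryl methyl ether cleavage with BBr3, followed by HBr/MeOH methanolysis of the aryl acetate on quench; the acetate keeps the C2–O bond from ionising during demethylation, and any C2 epimerisation after its removal returns to the trans isomer under acid.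

## Compound list

1 | 1,3,5-trimethoxybenzene | COc1cc(OC)cc(OC)c1 | starting material
2 | 4-methoxybenzoyl chloride | COc1ccc(cc1)C(Cl)=O | starting material
3 | (2-hydroxy-4,6-dimethoxyphenyl)(4-methoxyphenyl)methanone | COc1ccc(cc1)C(=O)c1c(O)cc(OC)cc1OC | intermediate
4 | 3,5-bis(benzyloxy)benzyl bromide | BrCc1cc(OCc2ccccc2)cc(OCc2ccccc2)c1 | starting material
5 | 2-[2-(3,5-bis(benzyloxy)phenyl)-1-(4-methoxyphenyl)ethenyl]-3,5-dimethoxyphenol (E/Z) | COc1ccc(cc1)C(=Cc1cc(OCc2ccccc2)cc(OCc2ccccc2)c1)c1c(O)cc(OC)cc1OC | intermediate
6 | (S)-triarylethane phenol | COc1ccc([C@H](Cc2cc(OCc3ccccc3)cc(OCc3ccccc3)c2)c2c(O)cc(OC)cc2OC)cc1 | intermediate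
7 | (S)-aryl triflate | COc1ccc([C@H](Cc2cc(OCc3ccccc3)cc(OCc3ccccc3)c2)c2c(OS(=O)(=O)C(F)(F)F)cc(OC)cc2OC)cc1 | intermediate
8 | 4-acetoxystyrene | CC(=O)Oc1ccc(C=C)cc1 | starting material
9 | (S)-E-stilbene acetate | COc1ccc([C@H](Cc2cc(OCc3ccccc3)cc(OCc3ccccc3)c2)c2c(/C=C/c3ccc(OC(C)=O)cc3)cc(OC)cc2OC)cc1 | intermediate
10 | (2S,3S)-epoxide, (S) at the benzylic CH | COc1ccc([C@H](Cc2cc(OCc3ccccc3)cc(OCc3ccccc3)c2)c2c([C@@H]4O[C@H]4c4ccc(OC(C)=O)cc4)cc(OC)cc2OC)cc1 | intermediate
11 | (5S,10S)-dibenzosuberane (R)-carbinol, bis-benzyl ether | COc1ccc([C@@H]2Cc3cc(OCc4ccccc4)cc(OCc4ccccc4)c3[C@H](c3cc(OC)cc(OC)c32)[C@@H](O)c2ccc(OC(C)=O)cc2)cc1 | intermediate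
12 | (5S,10S)-dibenzosuberane (R)-carbinol, free resorcinol | COc1ccc([C@@H]2Cc3cc(O)cc(O)c3[C@H](c3cc(OC)cc(OC)c32)[C@@H](O)c2ccc(OC(C)=O)cc2)cc1 | intermediate
13 | ampelopsin B tri-O-methyl ether 4-O-acetate | COc1ccc([C@@H]2Cc3cc(O)cc4c3[C@H](c3cc(OC)cc(OC)c32)[C@@H](c2ccc(OC(C)=O)cc2)O4)cc1 | intermediate
14 | ampelopsin B | Oc1ccc([C@@H]2Cc3cc(O)cc4c3[C@H](c3cc(O)cc(O)c32)[C@@H](c2ccc(O)cc2)O4)cc1 | target

## Summary

Total steps: 10. Longest linear sequence: 10 (1 → 14); 2, 4 and 8 enter directly as purchased building blocks.

Steps most likely to fail, with fallbacks: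

1. **Step 7 (7-exo epoxide–arene cyclisation).** Risks are Meinwald rearrangement, slow closure, or a mismatched pairing between the existing (S) centre and the (S,S)-epoxide. Fallback: make the same C–aryl bond from a carbonyl. Convert triflate 7 to the aldehyde (Pd, CO/H2), close the seven-membered ring by acid-mediated intramolecular hydroxyalkylation, debenzylate to the o-hydroxy diarylcarbinol, and build the dihydrobenzofuran by trans-selective [4+1] annulation of the derived o-quinone methide with a chiral 4-acetoxybenzyl sulfonium ylide.
2. **Step 3 (phosphoric acid transfer hydrogenation).** Risk is low ee from the di-ortho-substituted quinone methide. Fallback: switch to metal catalysis. O-triflate 5, separate or stereoselectively prepare one alkene isomer (stepwise Suzuki couplings on the gem-dibromoalkene of 3,5-bis(benzyloxy)benzaldehyde), and set the centre by Ir–N,P-catalysed asymmetric hydrogenation of the geometrically pure triarylethylene, which gives 7 directly.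
3. **Step 9 (Mitsunobu closure at a hindered benzylic carbinol).** Risk is E2 elimination to the exocyclic stilbene. Fallback: change from SN2 to a thermodynamic p-quinone methide closure. Remove the acetate (K2CO3, MeOH) and treat the 4-hydroxybenzylic alcohol with catalytic acid; the p-quinone methide is trapped by the adjacent phenol (oxa-1,6-addition) to give the trans-dihydrobenzofuran.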